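1. The ratio of capture agent to starting material charged is the quantity we carry. One capture agent takes up one intermediate A, so in this flask the capture ceiling, the largest fraction of the charge that trapped intermediate can hold, is 2.00 %. Capture agent is the limiting reagent of that step, with 0.0160 M against 0.80 M.

| flask | starting material | capture agent | remark | time |
|---|---|---|---|---|
| Sunday's | 0.80 M (fed, over 25 h) | 0.022 M | run made earlier |  |
| Wednesday's | 0.80 M (fed, over 25 h) | 0.035 M | run made earlier |  |
| Saturday's | 1.6 M (fed, over 25 h) | 0.016 M | run made earlier |  |
| flask | 0.80 M (fed, over 25 h) | 0.0160 M |  | 25 h |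

| run | time / h | decomposed reagent / % | target / % |
|---|---|---|---|
| Sunday's | 6.00 | 0 | 2.0 |
| Sunday's | 12.0 | 4.0 | 7.4 |
| Sunday's | 20.0 | 10.2 | 17.5 |
| Sunday's | 25.0 | 14.4 | 26.4 |
| Sunday's | 30.0 | 20.9 | 31.6 |
| Wednesday's | 2.50 | 1.0 | 0 |
| Wednesday's | 5.00 | 1.3 | 0.2 |
| Wednesday's | 8.00 | 1.3 | 3.5 |
| Wednesday's | 15.0 | 6.4 | 12.2 |
| Wednesday's | 30.0 | 18.2 | 34.1 |
| Saturday's | 6.00 | 2.0 | 3.0 |
| Saturday's | 12.0 | 5.5 | 7.9 |
| Saturday's | 20.0 | 10.4 | 19.4 |
| Saturday's | 25.0 | 13.0 | 26.1 |
| Saturday's | 30.0 | 19.5 | 34.1 |

(readings scatter by 1 percentage point)

1. amount of decomposed reagent in percent of the starting material charged, at 2.5 h, 8.0 h, 15 h and 25 h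

- percentages count the starting material that a species holds: one idle adduct counts as two
- target is meant together with its idle adduct
- the analysis behind the earlier runs scatters by 1 percentage point, standard deviation
- steps thought possible: starting material <-> intermediate A; starting material <-> intermediate B; starting material <-> intermediate C; intermediate C -> target; capture agent + intermediate A -> trapped intermediate; starting material + target <-> idle adduct; intermediate B -> decomposed reagent
- in an amount of target, one idle adduct counts as one target
- percentages count the whole charge, also what has not yet gone in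

2. We turn the question round. Were the capture agent to reshape the course of decomposed reagent, we would expect a ceiling near the reading of decomposed reagent. Sunday's reading at 25.0 h is 14.4 %, which is 7.20 times this flask's ceiling.

3. The runs test this. Wednesday's ceiling is 4.38 % and Saturday's is 1.00 %, so they stand 4.38 times apart. Yet their readings of decomposed reagent at 30.0 h differ by 1.3 percentage points, with a scatter of 1 point on each. These two runs differ in charge as well, so we add Sunday's, which has Wednesday's charge and reads 20.9 % at that time, against Wednesday's 18.2 %.

4. This flask's ceiling lies between Saturday's and Sunday's 2.75 %. We therefore take the mean of those two runs at 25.0 h, which is 13.7 %, as our own figure for the last point.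

5. The forecast gives 0.2 %, 1.8 %, 6 % and 14 %, on the ground, said of the decomposed reagent, that “It does not depend on the capture agent level or on doubling the concentration”. Its last point and our 13.7 % come from the same runs.

6. The flask gives 0.122 %, 1.96 %, 6.66 % and 15.6 %, and the forecast held within its tolerance.

    starting material ⇌ intermediate A (K = 3.90, k = 0.159 /h)
    starting material ⇌ intermediate B (K = 1.57, k = 0.135 /h)
    starting material ⇌ intermediate C (K = 2.19, k = 0.196 /h)
    intermediate C → target (k = 0.187 /h)
    capture agent + intermediate A → trapped intermediate (k = 0.0790 /M/h)
    starting material + target ⇌ idle adduct, settled at all times (K = 1.00 /M)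
    intermediate B → decomposed reagent (k = 0.130 /h)

7. Taking the trapping step away makes no difference to the decomposed reagent in this flask. At 25.0 h the flask holds 0.363 % as trapped intermediate, which is 18.1 % of its ceiling. Wednesday's ceiling of 4.38 % is a quarter of that run's 18.2 % at 30.0 h.

(Readings and results are simulated on assumed constants; the scatter is artificial.)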